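The trap in these runs is the material that goes missing. Epsilon and zeta both stand at 0.50 equiv, so a loss that needs reagent and a loss that doesn't grow alike in them, and a precise split of that loss would be an illusion.

| setting | epsilon | zeta | south | north-west | south-west | north | north-east |
|---|---|---|---|---|---|---|---|
| starting material | 6.7 mM | 20 mM | 10 mM | 10 mM | 10 mM | 10 mM | 10 mM |
| reagent in the second phase | 0.50 equiv | 0.50 equiv | 0.500 equiv | 1.00 equiv | 2.00 equiv | 4.00 equiv | 8.00 equiv |
| remark | run made earlier | run made earlier |  |  |  |  |  |
| time |  |  | 2.5 min | 2.5 min | 2.5 min | 2.5 min | 2.5 min |
| volume of the second phase over the first |  |  | 0.50 | 0.50 | 0.50 | 0.50 | 0.50 |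

| run | time / s | target / % | starting material / % |
|---|---|---|---|
| epsilon | 10.0 | 0.1 | 83.9 |
| epsilon | 15.0 | 0.8 | 80.5 |
| epsilon | 40.0 | 1.2 | 77.6 |
| epsilon | 90.0 | 6.1 | 72.1 |
| zeta | 25.0 | 3.1 | 76.5 |
| zeta | 50.0 | 6.9 | 71.4 |
| zeta | 60.0 | 8.7 | 70.3 |
| zeta | 90.0 | 12.8 | 63.7 |

(each reading ± 0.5 percentage points)

- a species is counted by the starting material in it: one side product counts as two
- in the second phase: reagent in the second phase; everything else is in the first
- charges count per volume of the first phase; a concentration in a rate is the amount of a species over the volume of its own phase; every rate counts per litre of the first phase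
- the earlier runs were read with a standard deviation of 0.5 percentage points
- steps that have been proposed: starting material <-> dormant form; reagent in the reaction phase <-> reagent in the second phase; starting material + reagent in the reaction phase -> target; starting material + target -> side product; reagent in the reaction phase + target -> over-reacted product
- the earlier runs hold the two phases in the same ratio of volumes as the flask asked about
- "hardly changes" means that all values lie within two and a half points (for a concentration: within two and a half percent of the largest)
- a step back or a flat step of under half a point counts as no turn

- amount of target at the end, in percent of the starting material charged for south, north-west, south-west, north, north-east, in this order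
- how the row runs (hardly changes / falls, then rises / falls all the way / rises, then falls / rises all the way)

I reckon with the pool W, starting material plus dormant form. At 40.0 s in epsilon, what is neither starting material nor target gives K, the dormant form per unit of starting material. That puts W in zeta at 90.0 s:

K = 0.273, W = 81.1 %, missing M = 6.10 %

Call θ = −ln W the exposure. I assume it grows with reagent charge times time, so zeta gives u, the exposure per equivalent in the 2.5 min flasks:

u = 0.349

Let s (a selectivity factor) be how much faster target over-reacts than the pool makes it. Then early on, over-reacted product ≈ s·P·P/(2W), and:

P = (e^(−θ) − e^(−sθ))/(s−1), peak at θ* = ln s/(s−1)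

At small θ, target follows θ; at large θ, it follows the dying pool. Nothing separates the two losses, so I give over-reaction half of M:

s = 3.02, θ* = 0.547, peak 19.2 % near 1.57 equivalents, north-east 3.03 %

Now I turn the question round. For a row that rises all the way, the last step must not go back, so P at north-east's θ = 2.79 would have to stand level with or above P at north's θ = 1.40; the peak itself may lie between the two. The two P are equal where e^(−θ) + e^(−sθ) = 1 at north's θ. That needs s below about 0.204, so over-reaction in zeta under about 0.21 percentage points, hardly any of M. The scatter of 0.5 points can't exclude this, but I expect a turn.

The forecast says 10 %, 19 %, 33 %, 47 %, 58 %, rises all the way: “Target then keeps rising with equivalents”.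

The flask gives 12.6 %, 19.3 %, 23.1 %, 16.6 %, 4.17 %: rises, then falls.

    starting material ⇌ dormant form (K = 0.270, k = 0.0300 s⁻¹)
    reagent in the reaction phase ⇌ reagent in the second phase, rate k2*([reagent in the reaction phase] - [reagent in the second phase]/K2) per volume of the first phase (partition coefficient = 0.700, kL = 0.00800 s⁻¹)
    starting material + reagent in the reaction phase → target (k = 0.710 L mol⁻¹ s⁻¹)
    starting material + target → side product (k = 0.220 L mol⁻¹ s⁻¹)
    reagent in the reaction phase + target → over-reacted product (k = 1.10 L mol⁻¹ s⁻¹)

The row turns at 2.0 equiv, where south-west holds 25.0 % of over-reacted product. With u, south-west's pool should stand at 49.7 %, and it stands at 46.5 %. For north-east, u gives 6.13 %, and the flask holds 4.68 %.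

All runs were computed from invented constants; scatter was added.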